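**Strategy.** Each half of epoxytwinol A is a 3-methylisochromane in disguise: the pyran ring (C1, O2, C3, C4) is fused at C4a=C8a to the epoxyquinol ring, and the halves are joined C1–C1′ and C4–C4′. The route treats C1–C1′ as glyoxal and the O2–C1 and C1–C8a bonds as oxa-Pictet–Spengler bonds. A C2-symmetric (2R,3S,4S,5R)-3,4-bis(2,5-dimethoxyphenyl)hexane-2,5-diol, which already holds C4–C4′ and both CHMe centres, is condensed with glyoxal bis(dimethyl acetal). One operation closes both pyran rings and the central eight-membered carbocycle and fixes C1/C1′. The two hydroquinone ether rings are then dearomatized and converted to the epoxyquinols.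

Key step: step 6

Numbering: each half is numbered as an isochromane (C1, O2, C3, C4, C4a, C5–C8, C8a; primes for the second half). In the target C5 is the ketone, C6/C7 the epoxide and C8 the carbinol.

Assumption: the chelated (Z)-enolates of the (S)-oxazolidinone in step 2 couple on the face anti to the benzyl group, as they do in alkylations, which corresponds to the (2S,3S) dimer.

Assumption: N-benzylcinchonidinium chloride is taken as the catalyst pseudoenantiomer that places the epoxide anti to the partner half in step 9; its cinchoninium counterpart would serve in the opposite case.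

Step 1
Reactants: 1 2-(2,5-dimethoxyphenyl)acetic acid; 2 (S)-4-benzyl-1,3-oxazolidin-2-one
Product: 4 (S)-4-benzyl-3-[2-(2,5-dimethoxyphenyl)acetyl]-1,3-oxazolidin-2-one, via pivalic mixed anhydride 3 (not isolated)
Conditions: PivCl, Et3N, THF, −20 °C; then 2, LiCl, −20 °C → rt
Reagents that add atoms: none
Why: Mixed-anhydride N-acylation of the oxazolidinone should give the imide without touching the aryl ethers; no stereocentre is formed.

Step 2
Reactants: 4 (S)-4-benzyl-3-[2-(2,5-dimethoxyphenyl)acetyl]-1,3-oxazolidin-2-one (two molecules)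
Product: 6 (2S,3S)-1,4-bis[(S)-4-benzyl-2-oxo-1,3-oxazolidin-3-yl]-2,3-bis(2,5-dimethoxyphenyl)butane-1,4-dione, via lithium enolate 5 (not isolated)
Conditions: LDA, THF, −78 °C; then TiCl4, −78 → 0 °C
Reagents that add atoms: none
Why: Oxidative enolate homocoupling by electron transfer to Ti(IV) should join the two α-carbons on the enolate faces anti to the benzyl groups, which sets both new centres (the future C4 and C4′) as S in a C2-symmetric dimer.

Step 3
Reactants: 6 (2S,3S)-1,4-bis[(S)-4-benzyl-2-oxo-1,3-oxazolidin-3-yl]-2,3-bis(2,5-dimethoxyphenyl)butane-1,4-dione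
Product: 7 S,S′-diethyl (2S,3S)-2,3-bis(2,5-dimethoxyphenyl)butanebis(thioate)
Conditions: EtSH, n-BuLi, THF, 0 °C
Reagents that add atoms: ethanethiol CCS
Why: Lithium ethanethiolate cleaves hindered N-acyl oxazolidinones at the exocyclic carbonyl (acyl substitution), and the weakly basic thiolate should not epimerize the α-aryl centres.

Step 4
Reactants: 7 S,S′-diethyl (2S,3S)-2,3-bis(2,5-dimethoxyphenyl)butanebis(thioate)
Product: 8 (3S,4S)-3,4-bis(2,5-dimethoxyphenyl)hexane-2,5-dione
Conditions: Me2CuLi (from MeLi, CuI), Et2O, −78 → −40 °C; NH4Cl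
Reagents that add atoms: methyllithium [Li]C
Why: Thioesters are acylated by lithium dialkylcuprates to ketones without over-addition, and the weakly basic reagent at low temperature should leave the benzylic α-centres intact.

Step 5
Reactants: 8 (3S,4S)-3,4-bis(2,5-dimethoxyphenyl)hexane-2,5-dione
Product: 9 (2R,3S,4S,5R)-3,4-bis(2,5-dimethoxyphenyl)hexane-2,5-diol
Conditions: (S)-Me-CBS (cat.), BH3·SMe2, THF, −20 °C; MeOH
Reagents that add atoms: none
Why: Corey–Bakshi–Shibata reduction with the branched CH(Ar) group as the large and methyl as the small substituent should give the (R)-carbinols, and this sense matches the Felkin–Anh preference of the (S)-α-aryl centres, so both ketones should give the 2,3-syn diol (the future C3 and C3′).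

Step 6
Reactants: 9 (2R,3S,4S,5R)-3,4-bis(2,5-dimethoxyphenyl)hexane-2,5-diol; 10 1,1,2,2-tetramethoxyethane
Product: 12 cage bis(5,8-dimethoxy-3-methylisochromane) joined C1–C1′ and C4–C4′ (1S,3R,4S in each half), via isochromane acetal 11 (not isolated)
Conditions: TfOH (20 mol %), CH2Cl2/HFIP 4:1, 0.01 M, −20 → 0 °C
Reagents that add atoms: none
Why: Triflic acid exchanges a methoxy group of 10 for a carbinol oxygen of 9 and ionizes the mixed acetal to the (E)-oxocarbenium ion O2=C1, which the arene attacks at C8a, the only free position ortho to the side chain, and the pendant dimethyl acetal of 11 then repeats the sequence with the second carbinol and arene (double oxa-Pictet–Spengler reaction; the closest known type is the formation of 5,8-dimethoxyisochromanes from 2-(2,5-dimethoxyphenyl)ethanols and acetals). Both pyran rings close in 6-endo-trig Friedel–Crafts attacks, and the second closure also completes the eight-membered carbocycle C1–C8a–C4a–C4–C4′–C4a′–C8a′–C1′, because C1–C1′ comes intact from 10 and C4–C4′ is already in 9. In the first closure the all-equatorial arrangement suffers peri strain with both the C5 and the C8 methoxy group and the all-axial one a 1,3-diaxial clash, so C1 should form with its substituent trans to the C3 methyl and cis to the C4–C4′ bond (1S). C1′ is then dictated by the cage, since only a cis-1,4 bridge across the second pyran ring can close. The step needs six-ring closure to win over seven-membered closure onto the remote oxygen and over intermolecular acetal exchange, which the ortho tether and high dilution should secure, and the irreversible C–C bond formation drains the reversible acetal equilibria towards 12.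

Step 7
Reactants: 12 cage bis(5,8-dimethoxy-3-methylisochromane) joined C1–C1′ and C4–C4′
Product: 13 octamethoxy cage in which both arene rings of 12 are 5,5,8,8-tetramethoxy-5,8-dihydro rings (quinone bisketals)
Conditions: anodic oxidation (Pt anode, undivided cell, constant current), 1% KOH in MeOH, 0 °C
Reagents that add atoms: methanol CO
Why: Anodic oxidation of 1,4-dimethoxyarenes in methanolic base (two-electron oxidation with ipso capture of methoxide at both oxygenated carbons) should convert each ring into its quinone bis(dimethyl ketal) without touching the cage stereocentres.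

Step 8
Reactants: 13 octamethoxy cage (bis(quinone bisketal))
Product: 14 cage bis(quinone monoketal) with ketones at C8 and C8′ and dimethyl ketals at C5 and C5′
Conditions: AcOH, H2O, acetone, 0 °C → rt
Reagents that add atoms: water O
Why: Acid hydrolysis of a quinone bisketal stops at the monoketal, and it should occur at C8 because the cation formed there is delocalized onto C4a, which carries the all-carbon C4 substituent, whereas the cation from C5 would sit on C8a next to the inductively withdrawing C1–O2 group.

Step 9
Reactants: 14 cage bis(quinone monoketal)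
Product: 15 bis(6,7-epoxide) of 14 with each epoxide oxygen anti to the partner half
Conditions: t-BuOOH, aq. NaOH, N-benzylcinchonidinium chloride (cat.), toluene, 0 °C
Reagents that add atoms: tert-butyl hydroperoxide CC(C)(C)OO
Why: Weitz–Scheffer epoxidation under chiral phase-transfer catalysis: the peroxide anion adds to C6 of the only unsubstituted enone double bond and closes at C7, the tetrasubstituted C4a=C8a bond being unreactive, and the face is chosen by the catalyst ion pair because the cage is too remote to bias it.

Step 10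
Reactants: 15 bis(6,7-epoxide) of 14
Product: 16 bis(8-alcohol) of 15 with each hydroxyl anti to its epoxide
Conditions: DIBAL-H, THF, −78 °C
Reagents that add atoms: none
Why: 1,2-Reduction of 4,4-dialkoxy-5,6-epoxycyclohexenones with DIBAL-H delivers hydride syn to the epoxide oxygen and should give the anti-epoxy alcohol at C8, while the C5 ketal keeps the second carbonyl masked so that regiochemistry is not in question.

Step 11
Reactants: 16 bis(8-alcohol) of 15
Product: 17 epoxytwinol A
Conditions: montmorillonite K10, wet CH2Cl2, rt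
Reagents that add atoms: water O
Why: Mild acid hydrolysis of the dimethyl ketals should unveil the C5 enones without opening the epoxides or ionizing the C1–O2 ethers, whose cations would be bridgehead-type and poorly stabilized.

**Compound list**

1 | 2-(2,5-dimethoxyphenyl)acetic acid | COc1ccc(OC)c(CC(=O)O)c1 | starting material
2 | (S)-4-benzyl-1,3-oxazolidin-2-one | O=C1OC[C@H](Cc2ccccc2)N1 | starting material
3 | 2-(2,5-dimethoxyphenyl)acetic pivalic anhydride | COc1ccc(OC)c(CC(=O)OC(=O)C(C)(C)C)c1 | intermediate
4 | (S)-4-benzyl-3-[2-(2,5-dimethoxyphenyl)acetyl]-1,3-oxazolidin-2-one | COc1ccc(OC)c(CC(=O)N2[C@@H](Cc3ccccc3)COC2=O)c1 | intermediate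
5 | lithium (Z)-enolate of 4 | [Li]O/C(=C\c1cc(OC)ccc1OC)N1[C@@H](Cc2ccccc2)COC1=O | intermediate
6 | (2S,3S)-1,4-bis[(S)-4-benzyl-2-oxo-1,3-oxazolidin-3-yl]-2,3-bis(2,5-dimethoxyphenyl)butane-1,4-dione | O=C(N1[C@@H](Cc2ccccc2)COC1=O)[C@H](c1cc(OC)ccc1OC)[C@@H](c1cc(OC)ccc1OC)C(=O)N1[C@@H](Cc2ccccc2)COC1=O | intermediate
7 | S,S′-diethyl (2S,3S)-2,3-bis(2,5-dimethoxyphenyl)butanebis(thioate) | CCSC(=O)[C@H](c1cc(OC)ccc1OC)[C@@H](c1cc(OC)ccc1OC)C(=O)SCC | intermediate
8 | (3S,4S)-3,4-bis(2,5-dimethoxyphenyl)hexane-2,5-dione | CC(=O)[C@H](c1cc(OC)ccc1OC)[C@@H](c1cc(OC)ccc1OC)C(C)=O | intermediate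
9 | (2R,3S,4S,5R)-3,4-bis(2,5-dimethoxyphenyl)hexane-2,5-diol | C[C@@H](O)[C@H](c1cc(OC)ccc1OC)[C@@H](c1cc(OC)ccc1OC)[C@@H](C)O | intermediate
10 | 1,1,2,2-tetramethoxyethane (glyoxal bis(dimethyl acetal)) | COC(OC)C(OC)OC | starting material
11 | (1S,3R,4S)-1-(dimethoxymethyl)-4-[(1S,2R)-1-(2,5-dimethoxyphenyl)-2-hydroxypropyl]-5,8-dimethoxy-3-methylisochromane | C[C@H]1O[C@H](C(OC)OC)c2c(OC)ccc(OC)c2[C@@H]1[C@@H](c1cc(OC)ccc1OC)[C@@H](C)O | intermediate
12 | cage bis(5,8-dimethoxy-3-methylisochromane) joined C1–C1′ and C4–C4′ (1S,3R,4S in each half) | C[C@H]1O[C@H]2c3c(OC)ccc(OC)c3[C@@H]1[C@H]1c3c(OC)ccc(OC)c3[C@@H]2O[C@@H]1C | intermediate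
13 | octamethoxy cage: 12 with both arene rings as 5,5,8,8-tetramethoxy-5,8-dihydro rings | C[C@H]1O[C@H]2C3=C(C(OC)(OC)C=CC3(OC)OC)[C@@H]1[C@H]1C3=C(C(OC)(OC)C=CC3(OC)OC)[C@@H]2O[C@@H]1C | intermediate
14 | cage bis(quinone monoketal): ketones at C8 and C8′, dimethyl ketals at C5 and C5′ | C[C@H]1O[C@H]2C3=C(C(OC)(OC)C=CC3=O)[C@@H]1[C@H]1C3=C(C(=O)C=CC3(OC)OC)[C@@H]2O[C@@H]1C | intermediate
15 | bis(6,7-epoxide) of 14, each epoxide oxygen anti to the partner half | C[C@H]1O[C@H]2C3=C(C(OC)(OC)[C@@H]4O[C@@H]4C3=O)[C@@H]1[C@H]1C3=C(C(=O)[C@H]4O[C@H]4C3(OC)OC)[C@@H]2O[C@@H]1C | intermediate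
16 | bis(8-alcohol) of 15, each hydroxyl anti to its epoxide | C[C@H]1O[C@H]2C3=C(C(OC)(OC)[C@@H]4O[C@@H]4[C@H]3O)[C@@H]1[C@H]1C3=C([C@H](O)[C@H]4O[C@H]4C3(OC)OC)[C@@H]2O[C@@H]1C | intermediate
17 | epoxytwinol A | C[C@H]1O[C@H]2C3=C(C(=O)[C@@H]4O[C@@H]4[C@H]3O)[C@@H]1[C@H]1C3=C([C@H](O)[C@H]4O[C@H]4C3=O)[C@@H]2O[C@@H]1C | target

**Totals.** Total step count: 11. Longest linear sequence: 11 steps (1 → 17).

**Steps most likely to fail**

1. Step 6. The second ring closure has to pass through an eight-membered cyclic oxocarbenium ion and may be outrun by intermolecular acetal exchange, or the first closure may give the C1 epimer that cannot bridge. The fallback sets out from 9 and comes back at 12, and makes C1–C1′ last instead of bringing it in with glyoxal. Diol 9 is cyclized twice with dimethoxymethane (BF3·OEt2, CH2Cl2); each ring closes on its own and no medium ring is involved, which gives the C4–C4′-linked bi(5,8-dimethoxy-3-methylisochromane) F1. DDQ in CH2Cl2/MeOH abstracts hydride from the benzylic, oxygen-bearing C1 positions and gives the bis(1-methoxy) acetal F2. Ionization of both acetals and one-electron reduction (TMSOTf, then SmI2, THF, high dilution) should couple the two α-alkoxybenzyl radicals in a pinacol-type closure to 12; only the cis-bridged cage can form.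

2. Step 8. Regiocontrol in the ketal hydrolysis may be lost (hydrolysis at C5 instead of C8, or on to the quinone). The fallback sets out from 12 and comes back at 14, and fixes the regiochemistry through the phenol that is left free. Ceric ammonium nitrate (MeCN/H2O) gives the cage bis(quinone) F3, and Na2S2O4 reduces it to the cage bis(hydroquinone) F4. One equivalent of MeI per ring (K2CO3, acetone) should methylate the C5 hydroxyl, because the C8 hydroxyl is hydrogen-bonded to the pyran oxygen and less nucleophilic; this gives the cage bis(8-hydroxy-5-methoxy) compound F5. PhI(OAc)2 in MeOH then oxidizes the free C8 phenol to the dienone with the dimethyl ketal at C5, which is 14.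

3. Step 9. Facial selectivity in the conjugate addition of the peroxide may be poor, since the cage hardly differentiates the two faces at C6. The fallback sets out from 14 and comes back at 15, and sets the face with a reduction that has a reliable model. (R)-Me-CBS with catecholborane (toluene, −78 °C) reduces C8=O with the tetrasubstituted C4a=C8a side as the large group and should give the bis(8-dienol) F6 with each hydroxyl anti to the partner half. VO(acac)2/t-BuOOH then epoxidizes C6=C7 syn to that hydroxyl, the shielded tetrasubstituted bond staying untouched, and gives the bis(syn-epoxy alcohol) F7. Dess–Martin oxidation returns the C8 ketones, which is 15.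

**Further compounds**

F1 | step 6 | C4–C4′-linked bi(5,8-dimethoxy-3-methylisochromane) (3R,4S in each half) | C[C@H]1OCc2c(OC)ccc(OC)c2[C@@H]1[C@H]1c2c(OC)ccc(OC)c2CO[C@@H]1C
F2 | step 6 | bis(1-methoxy) acetal of F1 (anomeric mixture) | C[C@H]1OC(OC)c2c(OC)ccc(OC)c2[C@@H]1[C@H]1c2c(OC)ccc(OC)c2C(OC)O[C@@H]1C
F3 | step 8 | cage bis(quinone): 12 with both rings as 5,8-diones | C[C@H]1O[C@H]2C3=C(C(=O)C=CC3=O)[C@@H]1[C@H]1C3=C(C(=O)C=CC3=O)[C@@H]2O[C@@H]1C
F4 | step 8 | cage bis(hydroquinone): 12 with four free phenols | C[C@H]1O[C@H]2c3c(O)ccc(O)c3[C@@H]1[C@H]1c3c(O)ccc(O)c3[C@@H]2O[C@@H]1C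
F5 | step 8 | cage bis(8-hydroxy-5-methoxy) compound | C[C@H]1O[C@H]2c3c(O)ccc(OC)c3[C@@H]1[C@H]1c3c(OC)ccc(O)c3[C@@H]2O[C@@H]1C
F6 | step 9 | bis(8-dienol) of 14, each hydroxyl anti to the partner half | C[C@H]1O[C@H]2C3=C(C(OC)(OC)C=C[C@@H]3O)[C@@H]1[C@H]1C3=C([C@@H](O)C=CC3(OC)OC)[C@@H]2O[C@@H]1C
F7 | step 9 | bis(syn-epoxy alcohol): 6,7-epoxides of F6 on the hydroxyl face | C[C@H]1O[C@H]2C3=C(C(OC)(OC)[C@@H]4O[C@@H]4[C@@H]3O)[C@@H]1[C@H]1C3=C([C@@H](O)[C@H]4O[C@H]4C3(OC)OC)[C@@H]2O[C@@H]1C
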